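The runs are simulated with constants of no real substance, noise included.

Reagent to left-handed substrate is the ratio you are choosing: 1.10 equiv in south-west or 0.550 equiv in south-east, twice the charge. Is the extra reagent worth it in excess of right-handed substrate?

| setting | green | grey | south-west | south-east |
|---|---|---|---|---|
| left-handed substrate | 1 M | 1 M | 1.0 M | 1.0 M |
| right-handed substrate | 1 M | 1 M | 1.0 M | 1.0 M |
| reagent | 0.82 equiv | 0.80 equiv | 1.10 equiv | 0.550 equiv |
| free catalyst | 15 mol% | 15 mol% | 15 mol% | 15 mol% |
| remark | run made earlier | run made earlier |  |  |
| time |  |  | 20 min | 20 min |

- green (time / min: right-handed substrate / %, left-handed substrate / %, left-handed product / %): 2.00: 50, 34, 13; 4.00: 49, 25, 14; 6.00: 50, 20, 17; 8.00: 48, 18, 17; 10.0: 46, 18, 19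
- grey (time / min: right-handed substrate / %, left-handed substrate / %, left-handed product / %): 0.833: 47, 38, 8; 1.50: 49, 35, 11; 3.00: 49, 31, 14; 5.00: 49, 23, 18; 10.0: 50, 15, 19

(each reading ± 1.5 percentage points)

- free catalyst is single-handed; left-handed substrate and right-handed substrate are mirror images of each other, charged as a racemate, each of them at the stated concentration
- an excess is the difference of the two amounts in percent of their sum
- an excess is below zero if the other one leads

- which one finishes higher in excess of right-handed substrate over left-handed substrate among what is left of the two ("neither" within 2 percentage points) (south-west / south-east / neither)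
- excess of right-handed substrate over left-handed substrate among what is left of the two at the end, south-west
- excess of right-handed substrate over left-handed substrate among what is left of the two at the end, south-east

Right-handed substrate stays near 49% in both runs, so the excess hangs on r, the left-handed substrate left. Let b be the reagent left, and count both as fractions of the two substrates charged, so r starts at 0.5 and b at the equivalents over 2. I assume one reagent removes one left-handed substrate, at a pace κ·r·b. Then r − b stays constant and ln(r/b) changes linearly with time, with slope κ(r − b). I call κ the apparent second-order constant, and read it mid-run, since the last readings swing with a scatter of 1.5 percentage points: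

κ(grey, 5.00 min) = 0.695 min⁻¹

κ(green, 6.00 min) = 0.740 min⁻¹

κ = 0.717 min⁻¹

Run forward to 20 min, this gives my own reckoning:

south-west: r = 3.99%, excess 84.9%

south-east: r = 23.0%, excess 36.1%

So I would charge south-west. The forecast, reading “a second-order approach to reagent exhaustion”, also names south-west, but gives 70% and 36%, so for south-west it stands below my figure.

The flasks give south-west, with 75.6% for south-west and 40.7% for south-east.

    free catalyst + left-handed substrate ⇌ catalyst intermediate A (K = 6.07 L mol⁻¹, k = 0.0849 L mol⁻¹ s⁻¹)
    free catalyst + right-handed substrate ⇌ catalyst intermediate B (K = 0.378 L mol⁻¹, k = 0.0544 L mol⁻¹ s⁻¹)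
    reagent + catalyst intermediate A → free catalyst + left-handed product (k = 0.0535 L mol⁻¹ s⁻¹)
    reagent + catalyst intermediate B → free catalyst + right-handed product (k = 0.00206 L mol⁻¹ s⁻¹)
    left-handed product ⇌ right-handed product (k = 0.00325 s⁻¹)
    2 free catalyst → spent catalyst A (k = 0.0104 L mol⁻¹ s⁻¹)
    reagent + free catalyst → spent catalyst B (k = 0.00404 L mol⁻¹ s⁻¹)

Neither flask has followed κ exactly: south-west holds 6.78% left-handed substrate against my 3.99%. The long run tests κ in both flasks. The pseudo-first-order lifetime of left-handed substrate, 1/(κb), with the reagent standing at 20 min, is 17.5 min in south-west, shorter than the 200 min of the long run. South-west is still moving: left that long, its left-handed substrate reaches 2.02% and its excess 92.1%. In south-east the lifetime is 568 min, longer than that run, with 0.89% of the reagent left, yet south-east has not come to rest either, and it moves against the fall in r that κ·r·b gives: its left-handed substrate rises from 20.8% to 22.4% and its excess falls from 40.7% to 37.8%, while catalyst intermediate A drops from 43.3% to 18.6% of the catalyst charged.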